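Guaiane numbering: C1 ring-fusion CH, C2 CH2, C3 C=O, C4 =C(CH3), C5 ring-fusion =C, C6 CH2, C7 CH bearing C11(CH3)2OAc, C8 CH–OCOEt, C9 CH2, C10 CH–CH3.
Cuts: both acyl groups; C8–O (back to a C8=C9 alkene); C4=C5 (aldol) and C1–C2 (enolate alkylation) of the cyclopentenone; the two methyl groups on C11 (back to an ester); last, C9–C10 and C7–C8 together, as a [5+2] cycloaddition of a vinylcyclopropane with acetylene.
Enabling feature: in the seven-membered ring the bridge C8–C9 joins the ends of the chain C10–C1–C5–C6–C7. Its middle atom C5, the β-carbon of the enone, is a latent ketone (donor OSi), and its end C7 bears the latent ester C11 (acceptor). C5–C6–C7 can therefore be a push–pull cyclopropane with C1=C10 as its propenyl arm.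
Forward: pentenone → silyloxydiene → cyclopropane → seven-membered ring (key step) → five-membered ring built on the regiodefined silyl enol ether → C8–OH → propionate, then acetate.
Stereochemistry: C7 from a Cu(I)–bis(oxazoline) cyclopropanation; C10 from C7 through the stereospecific, suprafacial [5+2]; C1 by alkylation anti to the C10 methyl (also the equilibrium position); C8 by a silicon tether from the C11 hydroxyl.

Key step: step 3

Remark: the Cu(I)–tBu-box catalyst is assumed to induce on diene 2 in the same sense as on other terminal alkenes, so the (R,R)-ligand should give the (1S)-ester. The opposite finding would only call for the (S,S)-ligand.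

Step 1
Reactants: 1 (E)-pent-3-en-2-one
Product: 2 (E)-2-(tert-butyldimethylsilyloxy)penta-1,3-diene
Conditions: TBSOTf, Et3N, CH2Cl2, 0 °C
Reagents that add atoms: tert-butyldimethylsilyl triflate, CC(C)(C)[Si](C)(C)OS(=O)(=O)C(F)(F)F
Why: Soft enolisation with O-silylation (silyl triflate/amine) removes a proton from the α′-methyl group, which should give the cross-conjugated 2-silyloxydiene and leave the E double bond untouched.

Step 2
Reactants: 2 (E)-2-(tert-butyldimethylsilyloxy)penta-1,3-diene; 3 ethyl diazoacetate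
Product: 4 ethyl (1S,2S)-2-(tert-butyldimethylsilyloxy)-2-[(E)-prop-1-enyl]cyclopropane-1-carboxylate
Conditions: CuOTf (2 mol %), (R,R)-tBu-box (2.2 mol %), slow addition of 3, CH2Cl2, 0 °C to rt; chromatography on Et3N-deactivated silica
Reagents that add atoms: none
Why: In this enantioselective copper-carbene cyclopropanation the electrophilic carbene attacks the electron-rich terminal enol-ether double bond, the ligand fixes the ester-bearing carbon (C7) as S, and the isomer with the ester cis to OTBS (trans to propenyl) is separated from its C2 epimer.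

Step 3
Reactants: 4 ethyl (1S,2S)-2-(tert-butyldimethylsilyloxy)-2-[(E)-prop-1-enyl]cyclopropane-1-carboxylate; 5 acetylene
Product: 6 ethyl (1S,4S)-6-(tert-butyldimethylsilyloxy)-4-methylcyclohepta-2,5-diene-1-carboxylate
Conditions: [Rh(CO)2Cl]2 (5 mol %), HC≡CH (1 atm), ClCH2CH2Cl, 40 °C; filtration through neutral alumina
Reagents that add atoms: none
Why: Rh(I) binds the propenyl double bond and inserts into the adjacent cyclopropane bond C5–C7 to give a rhodacyclohexene that is a π-allyl (C5–C1–C10) on one side and an α-ester σ-alkyl (C7) on the other; acetylene inserts at the allyl terminus (C9–C10), and reductive elimination from the rhodacyclooctadiene closes C7–C8 and returns Rh(I). The closest known reaction type is the rhodium-catalysed intermolecular [5+2] cycloaddition of 1-silyloxy-1-vinylcyclopropanes with alkynes, the homologue of the Diels–Alder reaction. The only ring closed is the seven-membered carbocycle, formed as a (5+2) union whose last event is a C(sp2)–C(sp3) reductive elimination and not an exo or endo attack on a π bond. C7 is carried over with retention because C8 takes the place of C5 on the rhodium-bearing side, and the new centre C10 is fixed by the same metal face: rhodium sits on the allyl face turned towards C7 and the methyl of the E-propenyl group is the outward (syn) allyl substituent, which places C10–CH3 cis to C7–CO2Et (1S,4S). The step needs cleavage of the substituted bond C5–C7 and not of C5–C6, which the vicinal push–pull pair (OTBS and alkenyl on C5, ester on C7) secures by weakening exactly this bond, in line with the behaviour of carbonyl-substituted cyclopropanes under [Rh(CO)2Cl]2. Acetylene is symmetric, so the two-carbon partner raises no regiochemical question, and its excess should let insertion outrun collapse of the metallacycle to a cyclopentene.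

Step 4
Reactants: 6 ethyl (1S,4S)-6-(tert-butyldimethylsilyloxy)-4-methylcyclohepta-2,5-diene-1-carboxylate
Product: 7 2-[(1S,4S)-6-(tert-butyldimethylsilyloxy)-4-methylcyclohepta-2,5-dien-1-yl]propan-2-ol
Conditions: MeMgBr (3.5 equiv), LaCl3·2LiCl (30 mol %), THF, 0 °C; pH 7 work-up
Reagents that add atoms: methylmagnesium bromide, C[Mg]Br
Why: Double Grignard addition to the ester builds C11(CH3)2OH, the lanthanum salt suppresses enolisation of the allylic α-CH (C7), and the TBS enol ether and both stereocentres are not touched.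

Step 5
Reactants: 7 2-[(1S,4S)-6-(tert-butyldimethylsilyloxy)-4-methylcyclohepta-2,5-dien-1-yl]propan-2-ol; 8 1-bromobut-2-yne
Product: 10 (2R,3S,6S)-2-(but-2-yn-1-yl)-6-(2-hydroxypropan-2-yl)-3-methylcyclohept-4-en-1-one, via TAS enolate 9 (not isolated)
Conditions: TASF (1.1 equiv), 8 (1.3 equiv), THF, −78 to 0 °C
Reagents that add atoms: none
Why: In this fluoride-induced regiospecific alkylation of a silyl enol ether, desilylation frees only the C1=C5 enolate, and its SN2 reaction with the propargylic bromide should occur on the face anti to the neighbouring C10 methyl, which sets C1 as R.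

Step 6
Reactants: 10 (2R,3S,6S)-2-(but-2-yn-1-yl)-6-(2-hydroxypropan-2-yl)-3-methylcyclohept-4-en-1-one
Product: 11 (2R,3S,6S)-6-(2-hydroxypropan-2-yl)-3-methyl-2-(2-oxobutyl)cyclohept-4-en-1-one
Conditions: Ph3PAuNTf2 (2 mol %), dioxane–H2O 10:1, 40 °C
Reagents that add atoms: water, O
Why: Gold(I)-catalysed alkyne hydration with 5-exo-dig assistance by the ring carbonyl places the new C=O at C3 (1,4-diketone), and the neutral conditions spare the tertiary alcohol and the C8=C9 alkene.

Step 7
Reactants: 11 (2R,3S,6S)-6-(2-hydroxypropan-2-yl)-3-methyl-2-(2-oxobutyl)cyclohept-4-en-1-one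
Product: 12 (5S,8S,8aR)-5-(2-hydroxypropan-2-yl)-3,8-dimethyl-4,5,8,8a-tetrahydroazulen-2(1H)-one
Conditions: KOH (2 %), EtOH–H2O, 70 °C
Reagents that add atoms: none
Why: In this intramolecular aldol condensation of a 1,4-diketone (cyclopentenone annulation) C4 attacks the C5 ketone and dehydration gives the tetrasubstituted enone, the bridged aldol from C6 to C3 cannot dehydrate and reverts, and the now epimerisable C1 should stay in the arrangement with C2 trans to the C10 methyl.

Step 8
Reactants: 12 (5S,8S,8aR)-5-(2-hydroxypropan-2-yl)-3,8-dimethyl-4,5,8,8a-tetrahydroazulen-2(1H)-one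
Product: 14 (1R,7R,8R,10S)-8,11-(dimethylsilanediyloxy)guai-4-en-3-one, via dimethylsilyl ether 13 (not isolated)
Conditions: Me2SiHCl, Et3N, DMAP (cat.), CH2Cl2, 0 °C; filter, concentrate; Karstedt's catalyst (0.5 mol % Pt), toluene, 60 °C
Reagents that add atoms: chlorodimethylsilane, C[SiH](C)Cl
Why: O-silylation is followed by platinum-catalysed intramolecular hydrosilylation of the homoallylic alcohol, in which the 5-exo closure delivers Si to C8 and H to C9 syn on the ring face that carries C11, and this sets C8.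

Step 9
Reactants: 14 (1R,7R,8R,10S)-8,11-(dimethylsilanediyloxy)guai-4-en-3-one
Product: 15 (5S,6R,8S,8aR)-6-hydroxy-5-(2-hydroxypropan-2-yl)-3,8-dimethyl-4,5,6,7,8,8a-hexahydroazulen-2(1H)-one
Conditions: 30 % H2O2, KF, KHCO3, THF–MeOH, rt
Reagents that add atoms: hydrogen peroxide, OO
Why: Tamao–Fleming oxidation replaces C8–Si by C8–OH with retention and frees the C11 hydroxyl, while the hindered tetrasubstituted enone should resist the weakly basic peroxide.

Step 10
Reactants: 15 (5S,6R,8S,8aR)-6-hydroxy-5-(2-hydroxypropan-2-yl)-3,8-dimethyl-4,5,6,7,8,8a-hexahydroazulen-2(1H)-one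
Product: 16 (5S,6R,8S,8aR)-5-(2-hydroxypropan-2-yl)-3,8-dimethyl-2-oxo-1,2,4,5,6,7,8,8a-octahydroazulen-6-yl propanoate
Conditions: (EtCO)2O (1.2 equiv), pyridine, DMAP (5 mol %), CH2Cl2, 0 °C
Reagents that add atoms: propionic anhydride, CCC(=O)OC(=O)CC
Why: In this DMAP-catalysed acylation the secondary C8–OH should react much faster than the tertiary C11–OH, so the diol is differentiated without protecting groups.

Step 11
Reactants: 16 (5S,6R,8S,8aR)-5-(2-hydroxypropan-2-yl)-3,8-dimethyl-2-oxo-1,2,4,5,6,7,8,8a-octahydroazulen-6-yl propanoate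
Product: 17 (5S,6R,8S,8aR)-5-(2-acetoxypropan-2-yl)-3,8-dimethyl-2-oxo-1,2,4,5,6,7,8,8a-octahydroazulen-6-yl propanoate
Conditions: Ac2O (5 equiv), Et3N, DMAP (1 equiv), CH2Cl2, 40 °C
Reagents that add atoms: acetic anhydride, CC(=O)OC(C)=O
Why: DMAP-promoted acetylation of the tertiary alcohol under non-acidic conditions avoids ionisation or elimination at C11 and acyl scrambling through a dioxanylium ion.

Compound list
1 | (E)-pent-3-en-2-one | C/C=C/C(C)=O | starting material
2 | (E)-2-(tert-butyldimethylsilyloxy)penta-1,3-diene | C/C=C/C(=C)O[Si](C)(C)C(C)(C)C | intermediate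
3 | ethyl diazoacetate | CCOC(=O)C=[N+]=[N-] | starting material
4 | ethyl (1S,2S)-2-(tert-butyldimethylsilyloxy)-2-[(E)-prop-1-enyl]cyclopropane-1-carboxylate (ester cis to OTBS) | CCOC(=O)[C@H]1C[C@]1(O[Si](C)(C)C(C)(C)C)/C=C/C | intermediate
5 | acetylene | C#C | starting material
6 | ethyl (1S,4S)-6-(tert-butyldimethylsilyloxy)-4-methylcyclohepta-2,5-diene-1-carboxylate (ester and methyl cis) | CCOC(=O)[C@@H]1C=C[C@H](C)C=C(O[Si](C)(C)C(C)(C)C)C1 | intermediate
7 | 2-[(1S,4S)-6-(tert-butyldimethylsilyloxy)-4-methylcyclohepta-2,5-dien-1-yl]propan-2-ol | CC(C)(O)[C@@H]1C=C[C@H](C)C=C(O[Si](C)(C)C(C)(C)C)C1 | intermediate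
8 | 1-bromobut-2-yne | CC#CCBr | starting material
9 | tris(dimethylamino)sulfonium (3S,6S)-6-(2-hydroxypropan-2-yl)-3-methylcyclohepta-1,4-dien-1-olate | CN(C)[S+](N(C)C)N(C)C.CC(C)(O)[C@@H]1C=C[C@H](C)C=C([O-])C1 | intermediate
10 | (2R,3S,6S)-2-(but-2-yn-1-yl)-6-(2-hydroxypropan-2-yl)-3-methylcyclohept-4-en-1-one | CC#CC[C@H]1C(=O)C[C@H](C(C)(C)O)C=C[C@@H]1C | intermediate
11 | (2R,3S,6S)-6-(2-hydroxypropan-2-yl)-3-methyl-2-(2-oxobutyl)cyclohept-4-en-1-one | CCC(=O)C[C@H]1C(=O)C[C@H](C(C)(C)O)C=C[C@@H]1C | intermediate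
12 | (5S,8S,8aR)-5-(2-hydroxypropan-2-yl)-3,8-dimethyl-4,5,8,8a-tetrahydroazulen-2(1H)-one, i.e. (1R,7S,10S)-11-hydroxyguaia-4,8-dien-3-one | C1=C[C@H](C)[C@H]2CC(=O)C(C)=C2C[C@@H]1C(C)(C)O | intermediate
13 | O-dimethylsilyl ether of 12 (HMe2Si on the C11 oxygen) | C1=C[C@H](C)[C@H]2CC(=O)C(C)=C2C[C@@H]1C(C)(C)O[SiH](C)C | intermediate
14 | (1R,7R,8R,10S)-8,11-(dimethylsilanediyloxy)guai-4-en-3-one (1,2-oxasilolane cis-fused at C7–C8; SiMe2 on C8, O on C11) | C[Si]3(C)[C@@H]1C[C@H](C)[C@H]2CC(=O)C(C)=C2C[C@@H]1C(C)(C)O3 | intermediate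
15 | (5S,6R,8S,8aR)-6-hydroxy-5-(2-hydroxypropan-2-yl)-3,8-dimethyl-4,5,6,7,8,8a-hexahydroazulen-2(1H)-one, i.e. (1R,7S,8R,10S)-8,11-dihydroxyguai-4-en-3-one | O[C@@H]1C[C@H](C)[C@H]2CC(=O)C(C)=C2C[C@@H]1C(C)(C)O | intermediate
16 | (5S,6R,8S,8aR)-5-(2-hydroxypropan-2-yl)-3,8-dimethyl-2-oxo-1,2,4,5,6,7,8,8a-octahydroazulen-6-yl propanoate | CCC(=O)O[C@@H]1C[C@H](C)[C@H]2CC(=O)C(C)=C2C[C@@H]1C(C)(C)O | intermediate
17 | (5S,6R,8S,8aR)-5-(2-acetoxypropan-2-yl)-3,8-dimethyl-2-oxo-1,2,4,5,6,7,8,8a-octahydroazulen-6-yl propanoate (CNP0288556.1) | CCC(=O)O[C@@H]1C[C@H](C)[C@H]2CC(=O)C(C)=C2C[C@@H]1C(C)(C)OC(C)=O | target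

Total steps: 11. Longest linear sequence: 11 steps (from 1).

Steps most likely to fail

Step 3. Rhodium may insert into the unsubstituted cyclopropane bond. The metallacycle may collapse to a cyclopentene before acetylene inserts. C-/O-enolate tautomerisation at rhodium may also erode the configuration at C7. The fallback sets out from 2 and comes back at 6.
- Ethyl diazoacetate 3 is added to acetaldehyde (DBU cat.) to give ethyl 2-diazo-3-hydroxybutanoate F1.
- POCl3/Et3N dehydrates F1 to ethyl 2-diazobut-3-enoate F2.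
- A chiral dirhodium tetraprolinate, Rh2(DOSP)4 in the antipode that leads to the 4S centre, transfers the vinylcarbene of F2 to the enol-ether double bond of 2. This gives ethyl (1R,2S)-2-(tert-butyldimethylsilyloxy)-1-ethenyl-2-[(E)-prop-1-enyl]cyclopropane-1-carboxylate F3.
- F3 undergoes a Cope rearrangement in the flask (formal [4+3]) to ethyl (4S)-6-(tert-butyldimethylsilyloxy)-4-methylcyclohepta-1,5-diene-1-carboxylate F4.
- Deconjugation (LDA, THF–DMPU, −78 °C, then kinetic α-protonation with acetic acid) moves the double bond to C8=C9 and gives 6, which is separated from its C7 epimer.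

Step 2. Carbene transfer may discriminate poorly between the OTBS and propenyl sides, may control the enantioface incompletely, and may partly attack the propenyl double bond. The fallback sets out from 2 and comes back at 7.
- (−)-Menthol is acylated with bromoacetyl bromide to (1R,2S,5R)-menthyl bromoacetate F5.
- N,N′-ditosylhydrazine/DBU converts F5 into (1R,2S,5R)-menthyl diazoacetate F6.
- Copper-catalysed cyclopropanation of 2 with F6 gives stereoisomers that are all diastereomers. The (1R,2S,5R)-menthyl (1S,2S)-2-(tert-butyldimethylsilyloxy)-2-[(E)-prop-1-enyl]cyclopropane-1-carboxylate F7 can therefore be purified by chromatography or crystallisation, whatever the selectivity of the carbene transfer.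
- F7 is taken through the conditions of step 3 to (1R,2S,5R)-menthyl (1S,4S)-6-(tert-butyldimethylsilyloxy)-4-methylcyclohepta-2,5-diene-1-carboxylate F8.
- The conditions of step 4 expel the auxiliary and give 7.

Step 5. Proton transfer between the enolate and the product may cause loss of regiochemical integrity and double alkylation, and O-alkylation or SN2′ attack on the propargylic bromide may compete. The fallback sets out from 7 and comes back at 11.
- 2-Nitrobutan-1-ol is dehydrated (phthalic anhydride, heat) to 2-nitrobut-1-ene F9.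
- 7 is capped (TMSCl, imidazole) as the trimethylsilyl ether of 7 F10.
- SnCl4 at −78 °C promotes a Mukaiyama–Michael addition of the silyl enol ether of F10 to F9 at C1, with no free enolate, and gives the aci-nitro adduct F11 in the flask.
- Aqueous work-up hydrolyses F11 (Nef reaction) and removes the TMS group. This gives diketone 11 directly, so step 6 is saved as well.

Further compounds
F1 | step 3 | ethyl 2-diazo-3-hydroxybutanoate | CCOC(=O)C(=[N+]=[N-])C(C)O
F2 | step 3 | ethyl 2-diazobut-3-enoate | CCOC(=O)C(=[N+]=[N-])C=C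
F3 | step 3 | ethyl (1R,2S)-2-(tert-butyldimethylsilyloxy)-1-ethenyl-2-[(E)-prop-1-enyl]cyclopropane-1-carboxylate | CCOC(=O)[C@@]1(C=C)C[C@]1(O[Si](C)(C)C(C)(C)C)/C=C/C
F4 | step 3 | ethyl (4S)-6-(tert-butyldimethylsilyloxy)-4-methylcyclohepta-1,5-diene-1-carboxylate | CCOC(=O)C1=CC[C@H](C)C=C(O[Si](C)(C)C(C)(C)C)C1
F5 | step 2 | (1R,2S,5R)-menthyl bromoacetate | CC(C)[C@@H]1CC[C@@H](C)C[C@H]1OC(=O)CBr
F6 | step 2 | (1R,2S,5R)-menthyl diazoacetate | CC(C)[C@@H]1CC[C@@H](C)C[C@H]1OC(=O)C=[N+]=[N-]
F7 | step 2 | (1R,2S,5R)-menthyl (1S,2S)-2-(tert-butyldimethylsilyloxy)-2-[(E)-prop-1-enyl]cyclopropane-1-carboxylate | CC(C)[C@@H]1CC[C@@H](C)C[C@H]1OC(=O)[C@H]2C[C@]2(O[Si](C)(C)C(C)(C)C)/C=C/C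
F8 | step 2 | (1R,2S,5R)-menthyl (1S,4S)-6-(tert-butyldimethylsilyloxy)-4-methylcyclohepta-2,5-diene-1-carboxylate | CC(C)[C@@H]1CC[C@@H](C)C[C@H]1OC(=O)[C@@H]2C=C[C@H](C)C=C(O[Si](C)(C)C(C)(C)C)C2
F9 | step 5 | 2-nitrobut-1-ene | CCC(=C)[N+](=O)[O-]
F10 | step 5 | trimethylsilyl ether of 7 | CC(C)(O[Si](C)(C)C)[C@@H]1C=C[C@H](C)C=C(O[Si](C)(C)C(C)(C)C)C1
F11 | step 5 | aci-nitro adduct, (2R,3S,6S)-2-(2-aci-nitrobutyl)-3-methyl-6-[2-(trimethylsilyloxy)propan-2-yl]cyclohept-4-en-1-one | CCC(C[C@H]1C(=O)C[C@H](C(C)(C)O[Si](C)(C)C)C=C[C@@H]1C)=[N+]([O-])O
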